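The route rests on disconnecting the C3–C4 bond of ring B (chromanone numbering: O1, C2, C3, C4 in ring B; C4a–C8a in ring A). C2 carries O1, a methyl group and a hydrogen just as C2 of lactic acid does, and the ketone carbon C4 sits on ring-A carbon C4a next to the O1-bearing C8a. A lactate-derived (R)-4-aryloxypent-2-enoate is therefore placed on that oxygen beside an aldehyde. One carbene-catalysed intramolecular Stetter reaction then forms C4–C3, closes ring B and sets C3 trans to C2. The precursor is a 2-formylaryl ether flanked by two MOM ethers, carrying the verbenone-derived cyclobutylmethyl group and an allyl enoate.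

Key step: step 14

Assumption: in steps 14, 18 and 19 the chiral catalyst is named by the centre it has to deliver; both antipodes of each are accessible, and the matched one is fixed in a pilot run.
Remark: oxidative cleavage of α-pinene itself leaves a two-carbon arm on the cyclobutane; the one-carbon arm needed here comes from commercial (1S,5S)-verbenone, which has the same ring configuration.
Remark: aryl methyl ethers and an ethyl ester would need boron halides or hydroxide for cleavage after ring B exists. The isopropenylcyclobutane would not survive the former and C2/C3 are at risk with the latter, so MOM ethers and an allyl ester are used.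
Abbreviation: Cbm = [(1R,3S)-2,2-dimethyl-3-(prop-1-en-2-yl)cyclobutyl]methyl.

Step 1
Reactants: 1 (1S,5S)-(−)-verbenone
Product: 2 (1S,3R)-3-acetyl-2,2-dimethylcyclobutane-1-carboxylic acid (cis-pinononic acid)
Conditions: RuCl3·xH2O (2 mol%), NaIO4 (4 equiv), MeCN/EtOAc/H2O, 23 °C
Reagents that add atoms: sodium periodate NaIO4, [Na+].[O-]I(=O)(=O)=O; water, O
Why: Ruthenium tetroxide formed in situ cleaves the enone C=C (oxidative alkene cleavage) and the α-keto acid loses CO2, so the four-membered ring and its two cis-related stereocentres pass unchanged into 2.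

Step 2
Reactants: 2 (1S,3R)-3-acetyl-2,2-dimethylcyclobutane-1-carboxylic acid
Product: 3 (1S,3S)-2,2-dimethyl-3-(prop-1-en-2-yl)cyclobutane-1-carboxylic acid
Conditions: Ph3PCH3Br (2.5 equiv), KOt-Bu (2.4 equiv), THF, 0→23 °C
Reagents that add atoms: methyltriphenylphosphonium bromide, C[P+](c1ccccc1)(c1ccccc1)c1ccccc1.[Br-]
Why: Wittig methylenation of the methyl ketone beside the inert carboxylate; the centre next to the ketone is not endangered because the cis-1,3-disubstituted cyclobutane is also the more stable epimer.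

Step 3
Reactants: 3 (1S,3S)-2,2-dimethyl-3-(prop-1-en-2-yl)cyclobutane-1-carboxylic acid
Product: 4 [(1S,3S)-2,2-dimethyl-3-(prop-1-en-2-yl)cyclobutyl]methanol
Conditions: LiAlH4, Et2O, 0→23 °C; aqueous NaOH work-up
Reagents that add atoms: none
Why: Hydride reduction of the carboxylic acid to the primary alcohol leaves the isolated 1,1-disubstituted alkene and both ring centres alone.

Step 4
Reactants: 4 [(1S,3S)-2,2-dimethyl-3-(prop-1-en-2-yl)cyclobutyl]methanol
Product: 5 (1S,3S)-1-(iodomethyl)-2,2-dimethyl-3-(prop-1-en-2-yl)cyclobutane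
Conditions: PPh3, I2, imidazole, CH2Cl2, 0→23 °C
Reagents that add atoms: iodine, II
Why: Appel iodination proceeds by SN2 displacement of the oxyphosphonium group at the primary carbon, so no cyclobutylcarbinyl cation and no ring expansion can arise.

Step 5
Reactants: 6 5-chlororesorcinol
Product: 7 1-chloro-3,5-bis(methoxymethoxy)benzene
Conditions: MOMCl (2.4 equiv), i-Pr2NEt, CH2Cl2, 0→23 °C
Reagents that add atoms: chloromethyl methyl ether, COCCl
Why: Williamson-type O-alkylation of both phenols installs acetal groups that direct the metalation of step 6 and later come off without protic acid.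

Step 6
Reactants: 7 1-chloro-3,5-bis(methoxymethoxy)benzene
Product: 9 5-chloro-2-iodo-1,3-bis(methoxymethoxy)benzene, via aryllithium 8 (not isolated)
Conditions: n-BuLi, THF, −78→0 °C; I2, −78 °C
Reagents that add atoms: iodine, II
Why: Directed ortho-metalation takes place at the carbon flanked by both chelating OMOM groups (para to chlorine, so no aryne can form) and iodine traps the aryllithium.

Step 7
Reactants: 5 (1S,3S)-1-(iodomethyl)-2,2-dimethyl-3-(prop-1-en-2-yl)cyclobutane; 9 5-chloro-2-iodo-1,3-bis(methoxymethoxy)benzene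
Product: 12 5-chloro-2-Cbm-1,3-bis(methoxymethoxy)benzene, via alkyllithium 10 (not isolated), via alkylzinc chloride 11 (not isolated)
Conditions: 5, t-BuLi (2.1 equiv), Et2O, −78 °C; ZnCl2 (THF), −78→23 °C; 9, Pd(OAc)2 (3 mol%), SPhos (6 mol%), THF, 50 °C
Reagents that add atoms: none
Why: Lithium–iodine exchange and transmetalation give a primary alkylzinc for a Negishi coupling in which C–I reacts far faster than C–Cl and the bulky biaryl phosphine copes with two ortho substituents; the cyclobutane centres are not involved.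

Step 8
Reactants: 12 5-chloro-2-Cbm-1,3-bis(methoxymethoxy)benzene
Product: 13 4-Cbm-3,5-bis(methoxymethoxy)phenol
Conditions: Pd2(dba)3 (2 mol%), tBuXPhos (8 mol%), KOH, 1,4-dioxane/H2O, 100 °C; aq. NH4Cl
Reagents that add atoms: potassium hydroxide KOH, [K+].[OH-]
Why: Palladium-catalysed C–O coupling of the aryl chloride with hydroxide unmasks the phenol para to the alkyl group under conditions that MOM ethers and the alkene tolerate.

Step 9
Reactants: 13 4-Cbm-3,5-bis(methoxymethoxy)phenol
Product: 14 3-Cbm-6-hydroxy-2,4-bis(methoxymethoxy)benzaldehyde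
Conditions: MgCl2, Et3N, (CH2O)n, MeCN, 80 °C
Reagents that add atoms: paraformaldehyde (formaldehyde), C=O
Why: Magnesium-mediated ortho-formylation of the phenoxide (Casnati–Skattebøl reaction) is ortho-specific, and the two ortho positions are equivalent by symmetry, so a single salicylaldehyde should result.

Step 10
Reactants: 15 ethyl (S)-lactate
Product: 16 ethyl (S)-2-[(tert-butyldimethylsilyl)oxy]propanoate
Conditions: TBSCl, imidazole, CH2Cl2, 23 °C
Reagents that add atoms: tert-butyldimethylsilyl chloride, CC(C)(C)[Si](C)(C)Cl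
Why: Silylation protects the secondary alcohol for the hydride reduction and does not touch the stereocentre.

Step 11
Reactants: 16 ethyl (S)-2-[(tert-butyldimethylsilyl)oxy]propanoate
Product: 18 allyl (S,E)-4-[(tert-butyldimethylsilyl)oxy]pent-2-enoate, via silyloxy aldehyde 17 (not isolated)
Conditions: i-Bu2AlH (1.05 equiv), CH2Cl2, −78 °C; Ph3P=CHCO2CH2CH=CH2, −78→23 °C
Reagents that add atoms: allyl (triphenylphosphoranylidene)acetate, C=CCOC(=O)C=P(c1ccccc1)(c1ccccc1)c1ccccc1
Why: Partial reduction to the aluminium hemiacetal and in situ Wittig olefination with the stabilised ylide give the E-enoate without isolating the configurationally labile α-silyloxy aldehyde.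

Step 12
Reactants: 18 allyl (S,E)-4-[(tert-butyldimethylsilyl)oxy]pent-2-enoate
Product: 19 allyl (S,E)-4-hydroxypent-2-enoate
Conditions: HF·pyridine, THF, 0→23 °C
Reagents that add atoms: none
Why: Buffered fluoride desilylation frees the alcohol without conjugate addition or ester exchange.

Step 13
Reactants: 14 3-Cbm-6-hydroxy-2,4-bis(methoxymethoxy)benzaldehyde; 19 allyl (S,E)-4-hydroxypent-2-enoate
Product: 20 allyl (R,E)-4-[4-Cbm-2-formyl-3,5-bis(methoxymethoxy)phenoxy]pent-2-enoate
Conditions: PPh3, DIAD, toluene, 0→23 °C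
Reagents that add atoms: none
Why: Mitsunobu etherification of the acidic salicylaldehyde hydroxyl proceeds by SN2 with inversion, turning the (S)-alcohol into the (R)-aryl ether; the electron-poor enoate disfavours SN2' attack and ionisation.

Step 14
Reactants: 20 allyl (R,E)-4-[4-Cbm-2-formyl-3,5-bis(methoxymethoxy)phenoxy]pent-2-enoate
Product: 21 allyl 2-[(2R,3R)-6-Cbm-5,7-bis(methoxymethoxy)-2-methyl-4-oxochroman-3-yl]acetate
Conditions: cis-1-amino-2-indanol-derived bicyclic N-C6F5 triazolium tetrafluoroborate (matched antipode, 20 mol%), KN(SiMe3)2 (20 mol%), toluene, 23 °C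
Reagents that add atoms: none
Why: The carbene freed from the triazolium salt adds to the aldehyde of 20 and, after proton transfer, the Breslow intermediate attacks the enoate β-carbon as an acyl anion equivalent; proton transfer to the ester enolate and loss of the carbene give the C4 ketone. The closest known reaction is the asymmetric intramolecular Stetter reaction of salicylaldehyde-derived 4-aryloxybut-2-enoates to 3-substituted chroman-4-ones. Ring B closes in the 6-exo-trig mode. The only new stereocentre, C3, is set by the enoate face that the catalyst exposes, while C2 (from lactate, inverted once in step 13) is not touched. The step needs trans over cis: with the C2–H eclipsing the E-alkene (A(1,3) strain) the tethered nucleophile reaches C3 on the face away from the C2 methyl, the matched catalyst antipode reinforces this, and trans is also the more stable epimer α to the ketone. The two ortho oxygen substituents slow addition to the aldehyde, which is why the electron-poor N-C6F5 carbene is chosen.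

Step 15
Reactants: 21 allyl 2-[(2R,3R)-6-Cbm-5,7-bis(methoxymethoxy)-2-methyl-4-oxochroman-3-yl]acetate
Product: 22 2-[(2R,3R)-6-Cbm-5,7-bis(methoxymethoxy)-2-methyl-4-oxochroman-3-yl]acetic acid
Conditions: Pd(PPh3)4 (5 mol%), morpholine (3 equiv), THF, 23 °C
Reagents that add atoms: none
Why: Zerovalent palladium ionises only the allyl ester (Tsuji–Trost deallylation, morpholine as allyl acceptor) and releases the acid at neutral pH, so neither C2 nor C3 can be lost through enolisation or retro-oxa-Michael opening.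

Step 16
Reactants: 22 2-[(2R,3R)-6-Cbm-5,7-bis(methoxymethoxy)-2-methyl-4-oxochroman-3-yl]acetic acid
Product: 24 (2R,3R)-6-Cbm-5,7-bis(methoxymethoxy)-2,3-dimethylchroman-4-one, via Barton ester 23 (not isolated)
Conditions: 1-hydroxypyridine-2(1H)-thione, DCC, DMAP (cat.), CH2Cl2, 0→23 °C, dark; t-BuSH (10 equiv), THF, visible light, 23 °C
Reagents that add atoms: none
Why: Barton reductive decarboxylation: the thiohydroxamate ester fragments to the primary radical on the C3 methylene, which the thiol reduces faster than it can add to the neighbouring ketone (1,2-acyl shift), leaving the C3 methyl group with C3 unchanged.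

Step 17
Reactants: 24 (2R,3R)-6-Cbm-5,7-bis(methoxymethoxy)-2,3-dimethylchroman-4-one
Product: 26 (2R,3R)-6-Cbm-5,7-dihydroxy-2,3-dimethylchroman-4-one, via bis(trimethylsilyl) ether 25 (not isolated)
Conditions: TMSOTf, 2,2'-bipyridyl, CH2Cl2, 0→23 °C; H2O; NaHCO3 work-up
Reagents that add atoms: none
Why: The silyl triflate–bipyridyl pair converts aryl MOM ethers into silyl ethers that water hydrolyses (acetal cleavage without protic acid), which spares the acid-labile isopropenylcyclobutane.

Step 18
Reactants: 26 (2R,3R)-6-Cbm-5,7-dihydroxy-2,3-dimethylchroman-4-one; 27 3-phenylpropiolaldehyde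
Product: 29 methyl (S)-3-[(2R,3R)-6-Cbm-5,7-dihydroxy-2,3-dimethyl-4-oxochroman-8-yl]-3-phenylpropanoate, via dihydrocoumarin lactone 28 (not isolated)
Conditions: 27 (1.3 equiv), cis-1-amino-2-indanol-derived bicyclic N-mesityl triazolium chloride (matched antipode, 10 mol%), i-Pr2NEt (10 mol%), toluene, 40 °C; then MeOH, K2CO3, 0→23 °C
Reagents that add atoms: methanol, CO
Why: The carbene turns the ynal into an α,β-unsaturated acyl azolium to which C8, the only free ring carbon of the acidic acylphloroglucinol, adds (carbene-catalysed [3+3] annulation of phenols and enols, Coates–Claisen-type pathway); O7 then closes the lactone, the chiral triazolium fixes the benzylic centre as S, and methanolysis opens the lactone to the ester.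

Step 19
Reactants: 29 methyl (S)-3-[(2R,3R)-6-Cbm-5,7-dihydroxy-2,3-dimethyl-4-oxochroman-8-yl]-3-phenylpropanoate
Product: 30 methyl (S)-3-[(2R,3R,6R)-6-Cbm-5-hydroxy-2,3-dimethyl-6-(3-methylbut-2-en-1-yl)-4,7-dioxo-3,4,6,7-tetrahydro-2H-chromen-8-yl]-3-phenylpropanoate
Conditions: NaH (2.0 equiv), THF, 0 °C; Pd2(dba)3·CHCl3 (2.5 mol%), N,N'-(cyclohexane-1,2-diyl)bis(2-diphenylphosphinobenzamide) (matched antipode, 7.5 mol%), prenyl acetate (1.1 equiv), 0→23 °C; aq. NH4Cl
Reagents that add atoms: prenyl acetate (3-methylbut-2-en-1-yl acetate), CC(C)=CCOC(C)=O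
Why: Proposed new method: zerovalent palladium ionises prenyl acetate to a π-prenyl complex and the dianion of 29 attacks its unsubstituted terminus through C6, the carbon flanked by both phenoxide oxygens, giving the linear prenyl group and a stabilised vinylogous-acid enolate (O-prenyl ethers re-ionise, C8 is shielded by its branched side chain, and the dianion cannot relactonise); the chiral pocket of the bisphosphine ligand is asked to choose the ring face and so set C6 as R, because the existing centres are too remote to do so; the closest known reactions are base- or palladium-mediated dearomative C-prenylation of acylphloroglucinols and palladium-catalysed asymmetric allylic dearomatisation of naphthols.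

Step 20
Reactants: 30 methyl ester of the target
Product: 31 (S)-3-[(2R,3R,6R)-6-Cbm-5-hydroxy-2,3-dimethyl-6-(3-methylbut-2-en-1-yl)-4,7-dioxo-3,4,6,7-tetrahydro-2H-chromen-8-yl]-3-phenylpropanoic acid (target)
Conditions: LiOH, THF/MeOH/H2O, 0→23 °C; 1 M HCl to pH 3, 0 °C
Reagents that add atoms: lithium hydroxide LiOH, [Li+].[OH-]
Why: Saponification of the methyl ester; under base the ring system is held as its delocalised enolate, and cold, mild acidification returns the free acid without touching the isopropenyl group.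

Compound list
1 | (1S,5S)-(−)-verbenone | CC1=CC(=O)[C@H]2C[C@@H]1C2(C)C | starting material
2 | (1S,3R)-3-acetyl-2,2-dimethylcyclobutane-1-carboxylic acid | CC(=O)[C@@H]1C[C@H](C(=O)O)C1(C)C | intermediate
3 | (1S,3S)-2,2-dimethyl-3-(prop-1-en-2-yl)cyclobutane-1-carboxylic acid | C=C(C)[C@@H]1C[C@H](C(=O)O)C1(C)C | intermediate
4 | [(1S,3S)-2,2-dimethyl-3-(prop-1-en-2-yl)cyclobutyl]methanol | C=C(C)[C@@H]1C[C@H](CO)C1(C)C | intermediate
5 | (1S,3S)-1-(iodomethyl)-2,2-dimethyl-3-(prop-1-en-2-yl)cyclobutane | C=C(C)[C@@H]1C[C@H](CI)C1(C)C | intermediate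
6 | 5-chlororesorcinol | Oc1cc(O)cc(Cl)c1 | starting material
7 | 1-chloro-3,5-bis(methoxymethoxy)benzene | COCOc1cc(Cl)cc(OCOC)c1 | intermediate
8 | [4-chloro-2,6-bis(methoxymethoxy)phenyl]lithium | [Li]c1c(OCOC)cc(Cl)cc1OCOC | intermediate
9 | 5-chloro-2-iodo-1,3-bis(methoxymethoxy)benzene | COCOc1cc(Cl)cc(OCOC)c1I | intermediate
10 | {[(1S,3S)-2,2-dimethyl-3-(prop-1-en-2-yl)cyclobutyl]methyl}lithium | C=C(C)[C@@H]1C[C@H](C[Li])C1(C)C | intermediate
11 | {[(1S,3S)-2,2-dimethyl-3-(prop-1-en-2-yl)cyclobutyl]methyl}zinc chloride | C=C(C)[C@@H]1C[C@H](C[Zn]Cl)C1(C)C | intermediate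
12 | 5-chloro-2-Cbm-1,3-bis(methoxymethoxy)benzene | C=C(C)[C@@H]1C[C@H](Cc2c(OCOC)cc(Cl)cc2OCOC)C1(C)C | intermediate
13 | 4-Cbm-3,5-bis(methoxymethoxy)phenol | C=C(C)[C@@H]1C[C@H](Cc2c(OCOC)cc(O)cc2OCOC)C1(C)C | intermediate
14 | 3-Cbm-6-hydroxy-2,4-bis(methoxymethoxy)benzaldehyde | C=C(C)[C@@H]1C[C@H](Cc2c(OCOC)cc(O)c(C=O)c2OCOC)C1(C)C | intermediate
15 | ethyl (S)-lactate | CCOC(=O)[C@H](C)O | starting material
16 | ethyl (S)-2-[(tert-butyldimethylsilyl)oxy]propanoate | CCOC(=O)[C@H](C)O[Si](C)(C)C(C)(C)C | intermediate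
17 | (S)-2-[(tert-butyldimethylsilyl)oxy]propanal | O=C[C@H](C)O[Si](C)(C)C(C)(C)C | intermediate
18 | allyl (S,E)-4-[(tert-butyldimethylsilyl)oxy]pent-2-enoate | C=CCOC(=O)/C=C/[C@H](C)O[Si](C)(C)C(C)(C)C | intermediate
19 | allyl (S,E)-4-hydroxypent-2-enoate | C=CCOC(=O)/C=C/[C@H](C)O | intermediate
20 | allyl (R,E)-4-[4-Cbm-2-formyl-3,5-bis(methoxymethoxy)phenoxy]pent-2-enoate | C=C(C)[C@@H]1C[C@H](Cc2c(OCOC)cc(O[C@H](C)/C=C/C(=O)OCC=C)c(C=O)c2OCOC)C1(C)C | intermediate
21 | allyl 2-[(2R,3R)-6-Cbm-5,7-bis(methoxymethoxy)-2-methyl-4-oxochroman-3-yl]acetate | C=C(C)[C@@H]1C[C@H](Cc2c(OCOC)cc3O[C@H](C)[C@@H](CC(=O)OCC=C)C(=O)c3c2OCOC)C1(C)C | intermediate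
22 | 2-[(2R,3R)-6-Cbm-5,7-bis(methoxymethoxy)-2-methyl-4-oxochroman-3-yl]acetic acid | C=C(C)[C@@H]1C[C@H](Cc2c(OCOC)cc3O[C@H](C)[C@@H](CC(=O)O)C(=O)c3c2OCOC)C1(C)C | intermediate
23 | 2-thioxopyridin-1(2H)-yl ester of 22 (Barton ester) | C=C(C)[C@@H]1C[C@H](Cc2c(OCOC)cc3O[C@H](C)[C@@H](CC(=O)On4ccccc4=S)C(=O)c3c2OCOC)C1(C)C | intermediate
24 | (2R,3R)-6-Cbm-5,7-bis(methoxymethoxy)-2,3-dimethylchroman-4-one | C=C(C)[C@@H]1C[C@H](Cc2c(OCOC)cc3O[C@H](C)[C@@H](C)C(=O)c3c2OCOC)C1(C)C | intermediate
25 | (2R,3R)-6-Cbm-2,3-dimethyl-5,7-bis(trimethylsilyloxy)chroman-4-one | C=C(C)[C@@H]1C[C@H](Cc2c(O[Si](C)(C)C)cc3O[C@H](C)[C@@H](C)C(=O)c3c2O[Si](C)(C)C)C1(C)C | intermediate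
26 | (2R,3R)-6-Cbm-5,7-dihydroxy-2,3-dimethylchroman-4-one | C=C(C)[C@@H]1C[C@H](Cc2c(O)cc3O[C@H](C)[C@@H](C)C(=O)c3c2O)C1(C)C | intermediate
27 | 3-phenylpropiolaldehyde | O=CC#Cc1ccccc1 | starting material
28 | lactone of 26 in which O7 and C8 are bridged by C(=O)–CH2–CH(Ph), benzylic carbon S (4-phenyl-3,4-dihydrocoumarin fused to ring A) | C=C(C)[C@@H]1C[C@H](Cc2c(O)c3C(=O)[C@H](C)[C@@H](C)Oc3c4c2OC(=O)C[C@H]4c5ccccc5)C1(C)C | intermediate
29 | methyl (S)-3-[(2R,3R)-6-Cbm-5,7-dihydroxy-2,3-dimethyl-4-oxochroman-8-yl]-3-phenylpropanoate | C=C(C)[C@@H]1C[C@H](Cc2c(O)c([C@@H](CC(=O)OC)c4ccccc4)c3O[C@H](C)[C@@H](C)C(=O)c3c2O)C1(C)C | intermediate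
30 | methyl (S)-3-[(2R,3R,6R)-6-Cbm-5-hydroxy-2,3-dimethyl-6-(3-methylbut-2-en-1-yl)-4,7-dioxo-3,4,6,7-tetrahydro-2H-chromen-8-yl]-3-phenylpropanoate | C=C(C)[C@@H]1C[C@H](C[C@@]2(CC=C(C)C)C(=O)C([C@@H](CC(=O)OC)c3ccccc3)=C3O[C@H](C)[C@@H](C)C(=O)C3=C2O)C1(C)C | intermediate
31 | (S)-3-[(2R,3R,6R)-6-Cbm-5-hydroxy-2,3-dimethyl-6-(3-methylbut-2-en-1-yl)-4,7-dioxo-3,4,6,7-tetrahydro-2H-chromen-8-yl]-3-phenylpropanoic acid | C=C(C)[C@@H]1C[C@H](C[C@@]2(CC=C(C)C)C(=O)C([C@@H](CC(=O)O)c3ccccc3)=C3O[C@H](C)[C@@H](C)C(=O)C3=C2O)C1(C)C | target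

Total step count: 20. Longest linear sequence: 15 steps (steps 1–4, 7–9 and 13–20, from verbenone 1).

Steps most likely to fail

1. Step 19. The ligand may fail to discriminate the two faces of the flat, fully substituted ring, giving poor facial selectivity at C6, and alkylation at C8 or on oxygen may compete. The fallback replaces catalyst control by substrate control and sets out from lactone 28, isolated by leaving out the methanolysis of step 18. In 28 the phenyl group is locked pseudo-axial on the ring face that carries the cyclobutylmethyl group in the target, so attack anti to phenyl leads to 6R. The sodium phenoxide of 28 (NaH, toluene) would be C-alkylated at the ortho carbon C6 with prenyl bromide to the C6-prenylated dienone enol lactone F1. LiOH in THF/H2O at 0 °C then opens the activated enol lactone and the route is rejoined at target 31.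

2. Step 14. The Breslow intermediate may form too slowly at the electron-rich, doubly ortho-substituted aldehyde, or the catalyst and the C2 centre may be poorly matched, so that ring closure stalls or gives cis material. The fallback builds ring B by aldol addition and C–O closure and sets out from aldehyde 14. EtMgBr (excess, THF, 0 °C) would give the 1-arylpropan-1-ol F2, and MnO2 the aryl ethyl ketone F3. A syn-selective boron aldol addition to acetaldehyde (Ipc2BOTf of the antipode leading to the 2R,3S adduct, i-Pr2NEt, the phenol carried as its boron aryloxide) would give the syn-aldol F4. Mitsunobu cyclisation (PPh3, DIAD) with inversion at the carbinol then closes ring B to the trans-dimethylchromanone, and the route is rejoined at 24.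

3. Step 18. O-Acylation of the phenol may outrun C–C bond formation at the hindered C8, or catalyst control at the benzylic carbon may be low. The fallback builds a coumarin first and sets out from diphenol 26. Magnesium-mediated formylation (MgCl2, Et3N, paraformaldehyde) at the only free position would give the 8-formyl diphenol F5. Still–Gennari olefination ((CF3CH2O)2P(O)CH2CO2Me, KN(SiMe3)2, 18-crown-6) gives the Z-enoate F6, which lactonises to the coumarin F7. Rhodium-catalysed asymmetric conjugate addition of phenylboronic acid (Rh(acac)(C2H4)2, Segphos antipode for the S centre, dioxane/H2O, 60 °C) would then give lactone 28, and methanolysis (K2CO3, MeOH) rejoins the route at 29.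

Further compounds
F1 | step 19 | C6-prenylated (6S) dienone enol lactone derived from 28 | C=C(C)[C@@H]1C[C@H](C[C@@]2(CC=C(C)C)C(OC(=O)C[C@H]4c5ccccc5)=C4C3=C(C2=O)C(=O)[C@H](C)[C@@H](C)O3)C1(C)C
F2 | step 14 | 1-[3-Cbm-6-hydroxy-2,4-bis(methoxymethoxy)phenyl]propan-1-ol (both carbinol epimers) | C=C(C)[C@@H]1C[C@H](Cc2c(OCOC)cc(O)c(C(O)CC)c2OCOC)C1(C)C
F3 | step 14 | 1-[3-Cbm-6-hydroxy-2,4-bis(methoxymethoxy)phenyl]propan-1-one | C=C(C)[C@@H]1C[C@H](Cc2c(OCOC)cc(O)c(C(=O)CC)c2OCOC)C1(C)C
F4 | step 14 | (2R,3S)-1-[3-Cbm-6-hydroxy-2,4-bis(methoxymethoxy)phenyl]-3-hydroxy-2-methylbutan-1-one | C=C(C)[C@@H]1C[C@H](Cc2c(OCOC)cc(O)c(C(=O)[C@H](C)[C@H](C)O)c2OCOC)C1(C)C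
F5 | step 18 | (2R,3R)-6-Cbm-5,7-dihydroxy-2,3-dimethyl-4-oxochromane-8-carbaldehyde | C=C(C)[C@@H]1C[C@H](Cc2c(O)c(C=O)c3O[C@H](C)[C@@H](C)C(=O)c3c2O)C1(C)C
F6 | step 18 | methyl (Z)-3-[(2R,3R)-6-Cbm-5,7-dihydroxy-2,3-dimethyl-4-oxochroman-8-yl]acrylate | C=C(C)[C@@H]1C[C@H](Cc2c(O)c(/C=C\C(=O)OC)c3O[C@H](C)[C@@H](C)C(=O)c3c2O)C1(C)C
F7 | step 18 | coumarin formed from F6 by lactonisation onto O7 | C=C(C)[C@@H]1C[C@H](Cc2c(O)c3C(=O)[C@H](C)[C@@H](C)Oc3c4c2OC(=O)C=C4)C1(C)C
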